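## Structural features

The target 32 is a bicyclic, dearomatised acylphloroglucinol. Ring A is a carbocycle (C4a, C5, C6, C7, C8, C8a) that carries an enolised β-triketone array (C4=O, C5–OH, C7=O), and ring B is a dihydropyran-4-one (O1, C2, C3, C4) fused to it across C4a=C8a. C2 (R) and C3 (S) are adjacent and carry cis methyl groups. C8 (R) is quaternary and bears a prenyl group and a ten-carbon 5-methyl-2-isopropenylhex-5-enyl arm whose own stereocentre (R) lies two bonds away. C6 carries a 3-hexanoic acid chain whose stereocentre (S) is isolated from the others. The fragile points are C3 (alpha to C4, it epimerises to the more stable trans isomer under base), three electron-rich alkenes (sensitive to acid and to radicals), the acidic and easily O-alkylated triketone, and the acid chain, which lactonises onto O5 or O7. The real difficulty is C8: it must become quaternary with two alkyl groups that both begin with CH2 and with no neighbouring stereocentre to direct it. A second difficulty is regiochemical, since ring A comes from a threefold-symmetric phenol and O5, O7, O8a, C6 and C8 must be told apart. The key step exploits that C4 is a ketone carbon bonded to C3, and C3 can be the β-carbon of a removable carboxyl group. The C3–C4 bond is therefore the bond made when an acyl anion at C4 adds to an enoate, and the O1–C2(CH3) unit is the skeleton of lactic acid.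

## Logic of the disconnections

32 to 30 and 31. The C8–CH2(prenyl) bond is cut. Removing one alkyl group from the only sp3 carbon of ring A returns an aromatic ring, so all earlier chemistry can be arene chemistry. The forward step must alkylate carbon and not oxygen, choose C8 over C6 and choose one face. Reversible π-allyl palladium chemistry with a chiral ligand answers this, with the enolised triketone anion as the thermodynamic sink.

30 to 29. The O5–C(=O) lactone bond and the O7–Si bond are re-formed. The lactone protects the acid and O5 at once and leaves O7 as the only phenol that needs a separate group. One hydroxide step must unmask both without epimerising C3.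

29 to 20 and 27 (through 28), and 20 to 19. The C8–CH2(arm) bond and then the C8–I bond are cut. After ring B exists, C8 is the only aromatic C–H, so halogenation has no choice to make. The arm arrives as a finished, stereodefined unit. The coupling must occur between two ortho oxygens and must avoid a free β-branched homoallylic radical, which would undergo vinyl shift and hexenyl cyclisation. An alkylzinc and palladium are therefore used.

27 back to 21 (through 25, 24, 23). The C–I bond comes from C–CO2H with loss of one carbon, the terminal methylene from a ketone, and the two carbonyls from the ring alkene of 21. The arm is the skeleton of 21 opened at C1=C2 with its stereocentre untouched. Ozone must take only the trisubstituted alkene, and the decarboxylative iodination must trap the radical faster than it rearranges.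

19 to 17 to 16. The C3 methyl is traced back to CH2CO2t-Bu. This adds the carbon that makes C3 the β-carbon of an ester and exposes the 1,4-dicarbonyl pattern. The forward decarboxylation must reduce the exocyclic radical before it attacks the C4 carbonyl.

16 to 15 (key). The C3–C4 bond is cut. Ring B and the C3 stereocentre are replaced by an aldehyde on C4a and an enoate ether on O8a. The forward step must give the cis isomer and must not let it epimerise.

15 to 9 and 14. The O8a–C2 bond is cut, with inversion in the forward direction. The union is convergent and takes C2 from the chiral pool. It requires SN2 and not SN2′ substitution, a reactive chelated phenol, and the other phenol already silylated.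

14 back to 10 (through 13, 12, 11). The enoate C=C is cut (Wittig) and the aldehyde is traced to the ester. The α-oxygenated aldehyde must not racemise.

9 to 8 to 6. The O–Si bond and the aryl–CHO bond are cut. Formylation creates a chelated and an unchelated phenol and so differentiates O8a from O7 without extra steps. It must occur between the lactone oxygen and a hydroxyl, not between the two hydroxyls.

6 to 3 to 1 and 2 (through 4, 5). The C–H bond at the propyl-bearing carbon is cut, then the aryl–C and O–C(=O) bonds of the pyranone. Lactone formation desymmetrises 1, and the side-chain stereocentre comes from a ligand-controlled hydride addition that must tolerate the phenols.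

## Other disconnections considered

Alternative 1: The C4a–C5 bond is cut. In precursor A1 the quaternary carbon already carries prenyl, arm, the cis-dimethyl dihydropyranone (through C8a) and a 2,2-dimethyl-1,3-dioxin-4-one (through C7). Heating would expel acetone, and the acylketene would acylate C4a, the nucleophilic α-carbon of the vinylogous ester, to close ring A as allyl ester A2. Deallylation would then give 32.
- In its favour: the closure is neutral and thermal, so C3 is not exposed to base. On this point it is better than the chosen plan. It needs no arene regiochemistry, and only one step follows the key step, against six on the main line here.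
- Against it: A1 needs a non-aromatic quaternary stereocentre with two CH2-linked groups and two sp2 carbons, so the C8 problem is moved into an acyclic setting with no evident catalytic handle. The acylketene can also be taken by the enone oxygen or by the three alkenes, and a 5-substituted dioxinone with a tertiary group at C6 is hard to prepare.
- Comparison: both plans close a six-membered ring intramolecularly. The three separately built fragments of A1 would probably make the whole route longer than the 19 steps planned here.

Alternative 2: The C6–C7 bond is cut. In A3 the quaternary carbon bears a methyl ester (C7) and a β-methoxy enone chain. Deprotonation at C6 and Claisen closure would give A4, ring A with O5 methylated.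
- In its favour: C8 would be fixed early by an enzymatic ester hydrolysis and not in the last step. This is a real advantage over the chosen plan if the enzyme distinguishes the two alkyl groups. No arene regiochemistry arises.
- Against it: ring B is still missing after the key step. C4a must be acylated, the cis-2,3-dimethylpyranone closed under enolising conditions (the thermodynamic trans isomer is favoured), and O5 demethylated beside three alkenes. The closure needs stoichiometric strong base, the ester attacked is neopentyl-like, and enzyme selectivity between prenyl and the branched arm cannot be predicted.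
- Comparison: the plan is better for C8 and worse for C2/C3. Step count would be comparable or higher.

Alternative 3: The C6–Cβ bond and the O7–acyl bond are cut. The prochiral ring A5 would react as its anion with anhydride A6, activated on a chiral isothiourea. Michael addition through C6 followed by lactonisation on O7 would give A7.
- In its favour: one catalytic step would attach the side chain, set its stereocentre and, by choosing one ring terminus, set C8. This is better step economy than the separate reduction and late prenylation used here. Both plans rely on Lewis-base organocatalysis, so they are equal in mechanistic reliability.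
- Against it: the two termini of A5 differ only through remote CH2-linked groups on C8, so the desymmetrisation has little to grip. The lactone closes on O7, so ring B with its cis-dimethyl pair and the demethylation of O5 remain. Making A5 requires geminal alkylation with an unactivated arm electrophile.
- Comparison: the chosen plan sets C8 no more securely, but it fixes C2 and C3 early from lactate and a catalyst.

Key step: step 9

Remark on numbering: atoms are discussed with the locants of 32 (O1, C2, C3, C4, C4a, C5 to C8, C8a); names of intermediates use the locants of their own ring systems.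

Assumption: the antipodes chosen for the three chiral catalysts (bisphosphine on copper hydride, aminoindanol triazolium salt, diaminocyclohexane bisphosphine on palladium) are those expected by analogy to give the stated configurations; the mirror-image catalyst is equally available.

Remark on configuration: inversion of the (S)-alcohol 14 gives the (R)-ether in 15, which is C2 of 32. Compound 16 is cis, and its propyl-bearing centre and that of 15 are S as in 32, so the skeletons of 15 and 16 need no correction.

## Steps

Step 1
Reactants: 1 phloroglucinol; 2 ethyl 3-oxohexanoate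
Product: 3 5,7-dihydroxy-4-propyl-2H-chromen-2-one
Conditions: CH3SO3H, rt
Reagents that add atoms: none
Why: Pechmann condensation; because 1 is threefold symmetric, ring attack and lactonisation onto a neighbouring hydroxyl can give only one constitution.

Step 2
Reactants: 3 5,7-dihydroxy-4-propyl-2H-chromen-2-one
Product: 6 (4S)-5,7-dihydroxy-4-propylchroman-2-one, via bis-trimethylsilyl ether 4 (not isolated), via silyl ketene acetal 5 (not isolated)
Conditions: (Me3Si)2NH, cat. (NH4)2SO4, toluene, reflux, evaporate; Cu(OAc)2·H2O (3 mol %), (R)-DTBM-SEGPHOS (3 mol %), (EtO)2MeSiH (2 equiv), toluene, 0 °C to rt; then 1 M HCl, THF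
Reagents that add atoms: none
Why: Ligand-controlled copper hydride 1,4-reduction of a coumarin, in which the chiral bisphosphine selects the face of C4 that receives hydride. The phenols are masked in the flask, and without an alcohol additive the product rests as ketene acetal 5, which resists further reduction until acid releases lactone and phenols.

Step 3
Reactants: 6 (4S)-5,7-dihydroxy-4-propylchroman-2-one
Product: 8 (4S)-5,7-dihydroxy-2-oxo-4-propylchromane-8-carbaldehyde, via iminium chloride 7 (not isolated)
Conditions: POCl3, DMF, MeCN, 0 °C to rt; then aq. NaOAc, rt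
Reagents that add atoms: N,N-dimethylformamide CN(C)C=O; water O
Why: Vilsmeier–Haack formylation. Attack at C8 places the para position of the arenium ion on the carbon bearing the free 5-hydroxyl, whereas attack at C6 would place it on the carbon bearing the weakly donating lactone oxygen, so C8 should be preferred.

Step 4
Reactants: 8 (4S)-5,7-dihydroxy-2-oxo-4-propylchromane-8-carbaldehyde
Product: 9 (4S)-5-(tert-butyldimethylsilyloxy)-7-hydroxy-2-oxo-4-propylchromane-8-carbaldehyde
Conditions: t-BuMe2SiCl (1.05 equiv), imidazole, CH2Cl2, 0 °C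
Reagents that add atoms: tert-butyldimethylsilyl chloride CC(C)(C)[Si](C)(C)Cl
Why: Selective silylation; the 7-hydroxyl is held in a hydrogen bond to the aldehyde, so the more acidic, unchelated 5-hydroxyl (para to the aldehyde) reacts.

Step 5
Reactants: 10 ethyl (S)-lactate
Product: 11 ethyl (S)-2-(tert-butyldimethylsilyloxy)propanoate
Conditions: t-BuMe2SiCl, imidazole, DMF, rt
Reagents that add atoms: tert-butyldimethylsilyl chloride CC(C)(C)[Si](C)(C)Cl
Why: Standard silyl ether formation; the stereocentre is not involved.

Step 6
Reactants: 11 ethyl (S)-2-(tert-butyldimethylsilyloxy)propanoate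
Product: 13 tert-butyl (S,E)-4-(tert-butyldimethylsilyloxy)pent-2-enoate, via silyloxypropanal 12 (not isolated)
Conditions: (i-Bu)2AlH, CH2Cl2, −78 °C; then Ph3P=CHCO2t-Bu, −78 °C to rt
Reagents that add atoms: tert-butyl (triphenylphosphoranylidene)acetate CC(C)(C)OC(=O)C=P(c1ccccc1)(c1ccccc1)c1ccccc1
Why: Half-reduction through the aluminium hemiacetal and in situ Wittig olefination with a stabilised ylide (E-selective); the configurationally labile α-silyloxy aldehyde is never isolated.

Step 7
Reactants: 13 tert-butyl (S,E)-4-(tert-butyldimethylsilyloxy)pent-2-enoate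
Product: 14 tert-butyl (S,E)-4-hydroxypent-2-enoate
Conditions: Bu4NF, AcOH, THF, 0 °C to rt
Reagents that add atoms: none
Why: Buffered fluoride desilylation; the E geometry prevents lactonisation and the buffer suppresses base-induced isomerisation of the γ-hydroxy enoate.

Step 8
Reactants: 9 (4S)-5-(tert-butyldimethylsilyloxy)-7-hydroxy-2-oxo-4-propylchromane-8-carbaldehyde; 14 tert-butyl (S,E)-4-hydroxypent-2-enoate
Product: 15 tert-butyl (R,E)-4-{[(4S)-5-(tert-butyldimethylsilyloxy)-8-formyl-2-oxo-4-propylchroman-7-yl]oxy}pent-2-enoate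
Conditions: PPh3, i-PrO2CN=NCO2i-Pr, toluene, 0 °C to rt
Reagents that add atoms: none
Why: Mitsunobu etherification; the acidic salicylaldehyde-type phenol displaces the activated allylic alcohol by SN2 with inversion (S to R). Attack at the enoate α-carbon (SN2′) is electronically disfavoured.

Step 9
Reactants: 15 tert-butyl (R,E)-4-{[(4S)-5-(tert-butyldimethylsilyloxy)-8-formyl-2-oxo-4-propylchroman-7-yl]oxy}pent-2-enoate
Product: 16 tert-butyl 2-[(4S,8R,9S)-5-(tert-butyldimethylsilyloxy)-8-methyl-2,10-dioxo-4-propyl-3,4,9,10-tetrahydro-2H,8H-pyrano[2,3-f]chromen-9-yl]acetate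
Conditions: cis-1-amino-2-indanol-derived N-C6F5 triazolium tetrafluoroborate (20 mol %), KN(SiMe3)2 (18 mol %), toluene, 0 to 23 °C; AcOH quench
Reagents that add atoms: none
Why: Deprotonation of the triazolium salt gives the carbene, which adds to the C4a aldehyde; proton transfer gives the Breslow intermediate, an acyl anion equivalent at C4. This carbon adds to the β-carbon of the (E)-enoate (the future C3) in a 6-exo-trig closure of ring B, and proton transfer with loss of the carbene releases the ketone; the closest known reaction is the enantioselective intramolecular Stetter cyclisation of salicylaldehyde-derived 4-aryloxybut-2-enoates to 3-substituted chroman-4-ones. C2 is not touched and keeps the R configuration set by the Mitsunobu inversion. C3 is created in the carbon–carbon bond-forming event, so its configuration depends on which enoate face the carbene-bound nucleophile reaches; the catalyst antipode is chosen so that its intrinsic preference gives 3S, with the acetate arm cis to the C2 methyl. The allylic ether centre faces only a vinylic hydrogen in the E-alkene, so its own A(1,3) bias is small and the catalyst should dominate. Chemoselectivity for 1,4-addition over benzoin-type dimerisation is secured by the two ortho oxygens, which shield the aldehyde from a second aldehyde, and by the tether; acylation of the carbene by the aryl lactone is reversible. Survival of the kinetic cis isomer is secured by using less base than azolium salt, so that no free amide base remains, and by the acid quench.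

Step 10
Reactants: 16 tert-butyl 2-[(4S,8R,9S)-5-(tert-butyldimethylsilyloxy)-8-methyl-2,10-dioxo-4-propyl-3,4,9,10-tetrahydro-2H,8H-pyrano[2,3-f]chromen-9-yl]acetate
Product: 17 2-[(4S,8R,9S)-5-(tert-butyldimethylsilyloxy)-8-methyl-2,10-dioxo-4-propyl-3,4,9,10-tetrahydro-2H,8H-pyrano[2,3-f]chromen-9-yl]acetic acid
Conditions: CF3CO2H, CH2Cl2, 0 °C
Reagents that add atoms: none
Why: Acidolysis of the tert-butyl ester with loss of isobutene; aryl silyl ether and lactone tolerate the acid, and cold acid should not enolise C9.

Step 11
Reactants: 17 2-[(4S,8R,9S)-5-(tert-butyldimethylsilyloxy)-8-methyl-2,10-dioxo-4-propyl-3,4,9,10-tetrahydro-2H,8H-pyrano[2,3-f]chromen-9-yl]acetic acid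
Product: 19 (4S,8R,9S)-5-(tert-butyldimethylsilyloxy)-8,9-dimethyl-4-propyl-3,4,8,9-tetrahydro-2H,10H-pyrano[2,3-f]chromene-2,10-dione, via thiohydroxamate ester 18 (not isolated)
Conditions: N-hydroxypyridine-2-thione, DCC, CH2Cl2, dark, 0 °C; then t-BuSH (10 equiv), visible light, rt
Reagents that add atoms: none
Why: Barton reductive decarboxylation; photolysis of ester 18 gives the exocyclic primary radical, which takes hydrogen from the thiol and leaves the adjacent stereocentre untouched. The large excess of thiol should quench the radical before it can add to the C10 carbonyl (Dowd–Beckwith ring expansion).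

Step 12
Reactants: 19 (4S,8R,9S)-5-(tert-butyldimethylsilyloxy)-8,9-dimethyl-4-propyl-3,4,8,9-tetrahydro-2H,10H-pyrano[2,3-f]chromene-2,10-dione
Product: 20 (4S,8R,9S)-5-(tert-butyldimethylsilyloxy)-6-iodo-8,9-dimethyl-4-propyl-3,4,8,9-tetrahydro-2H,10H-pyrano[2,3-f]chromene-2,10-dione
Conditions: NIS (1.1 equiv), CF3CO2H (1 equiv), MeCN, 0 °C to rt
Reagents that add atoms: N-iodosuccinimide O=C1CCC(=O)N1I
Why: Electrophilic aromatic iodination; C6 of this ring system (C8 of 32) is the only aromatic C–H and lies ortho to two oxygens, so no regiochemical choice exists.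

Step 13
Reactants: 21 (R)-limonene
Product: 23 (3R)-6-oxo-3-(prop-1-en-2-yl)heptanal, via secondary ozonide 22 (not isolated)
Conditions: O3 (1.0 equiv, Sudan Red 7B end point), CH2Cl2, −78 °C; then PPh3, −78 °C to rt
Reagents that add atoms: ozone [O-][O+]=O
Why: Ozonolysis; the trisubstituted ring alkene is more electron-rich than the isopropenyl group and reacts first. The stereocentre is β to both new carbonyl groups and cannot epimerise.

Step 14
Reactants: 23 (3R)-6-oxo-3-(prop-1-en-2-yl)heptanal
Product: 24 (3R)-6-oxo-3-(prop-1-en-2-yl)heptanoic acid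
Conditions: NaClO2, NaH2PO4, 2-methylbut-2-ene, t-BuOH/H2O, 0 °C to rt
Reagents that add atoms: sodium chlorite [Na+].[O-]Cl=O
Why: Pinnick oxidation; the scavenger alkene removes hypochlorous acid and protects the isopropenyl group.

Step 15
Reactants: 24 (3R)-6-oxo-3-(prop-1-en-2-yl)heptanoic acid
Product: 25 (3R)-6-methyl-3-(prop-1-en-2-yl)hept-6-enoic acid
Conditions: Ph3PCH3Br (2.5 equiv), KOt-Bu (3.5 equiv), THF, 0 °C to rt
Reagents that add atoms: methyltriphenylphosphonium bromide C[P+](c1ccccc1)(c1ccccc1)c1ccccc1.[Br-]
Why: Wittig methylenation of the ketone; the carboxylate formed first is inert to the ylide, and the stereocentre is remote from both acidic positions.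

Step 16
Reactants: 25 (3R)-6-methyl-3-(prop-1-en-2-yl)hept-6-enoic acid
Product: 27 (3S)-3-(iodomethyl)-2,6-dimethylhepta-1,6-diene, via thiohydroxamate ester 26 (not isolated)
Conditions: N-hydroxypyridine-2-thione, DCC, CH2Cl2, dark, rt; then CHI3 (2 equiv), visible light, rt
Reagents that add atoms: iodoform IC(I)I
Why: Barton iododecarboxylation; iodine-atom transfer from iodoform at high concentration should trap the primary radical before vinyl shift or hexenyl cyclisation. The spatial arrangement is unchanged; the descriptor becomes S only because CH2I outranks isopropenyl.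

Step 17
Reactants: 27 (3S)-3-(iodomethyl)-2,6-dimethylhepta-1,6-diene; 20 (4S,8R,9S)-5-(tert-butyldimethylsilyloxy)-6-iodo-8,9-dimethyl-4-propyl-3,4,8,9-tetrahydro-2H,10H-pyrano[2,3-f]chromene-2,10-dione
Product: 29 (4S,8R,9S)-5-(tert-butyldimethylsilyloxy)-8,9-dimethyl-6-[(2R)-5-methyl-2-(prop-1-en-2-yl)hex-5-en-1-yl]-4-propyl-3,4,8,9-tetrahydro-2H,10H-pyrano[2,3-f]chromene-2,10-dione, via alkylzinc iodide 28 (not isolated)
Conditions: 27, Zn dust (activated by Me3SiCl and BrCH2CH2Br), LiCl, THF, 25–40 °C; then 20, Pd(OAc)2 (3 mol %), SPhos (6 mol %), THF, rt to 45 °C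
Reagents that add atoms: none
Why: Negishi coupling of a primary alkylzinc with a hindered aryl iodide. Transmetalation and reductive elimination are two-electron steps, so the homoallylic arm cannot rearrange. The neutral zinc reagent leaves ketone, lactone and the C9 stereocentre alone, and the bulky biaryl phosphine favours reductive elimination over β-hydride loss.

Step 18
Reactants: 29 (4S,8R,9S)-5-(tert-butyldimethylsilyloxy)-8,9-dimethyl-6-[(2R)-5-methyl-2-(prop-1-en-2-yl)hex-5-en-1-yl]-4-propyl-3,4,8,9-tetrahydro-2H,10H-pyrano[2,3-f]chromene-2,10-dione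
Product: 30 (3S)-3-{(2R,3S)-5,7-dihydroxy-2,3-dimethyl-8-[(2R)-5-methyl-2-(prop-1-en-2-yl)hex-5-en-1-yl]-4-oxochroman-6-yl}hexanoic acid
Conditions: LiOH (5 equiv), THF/MeOH/H2O, 0 °C to rt; then cold 1 M HCl to pH 4
Reagents that add atoms: lithium hydroxide [Li+].[OH-]
Why: Saponification of the aryl lactone and cleavage of the aryl silyl ether by hydroxide. The two phenoxides formed push charge into the C4 carbonyl and should lower the acidity of C3, and cold, mild acidification avoids relactonisation.

Step 19
Reactants: 30 (3S)-3-{(2R,3S)-5,7-dihydroxy-2,3-dimethyl-8-[(2R)-5-methyl-2-(prop-1-en-2-yl)hex-5-en-1-yl]-4-oxochroman-6-yl}hexanoic acid; 31 3-methylbut-2-en-1-yl acetate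
Product: 32 (3S)-3-{(2R,3S,8R)-5-hydroxy-2,3-dimethyl-8-(3-methylbut-2-en-1-yl)-8-[(2R)-5-methyl-2-(prop-1-en-2-yl)hex-5-en-1-yl]-4,7-dioxo-3,4,7,8-tetrahydro-2H-chromen-6-yl}hexanoic acid
Conditions: Pd2(dba)3·CHCl3 (2.5 mol %), (R,R)-N,N'-bis(2-diphenylphosphinobenzoyl)cyclohexane-1,2-diamine (7.5 mol %), Cs2CO3 (2.2 equiv), THF, 0 °C to rt; then 1 M HCl
Reagents that add atoms: none
Why: Tsuji–Trost dearomative allylation of an acylphloroglucinol. The O7 phenoxide attacks the unsubstituted terminus of the π-prenyl palladium complex through C8, which bears a primary alkyl group, in preference to C6, which bears a secondary one. O-allylation of phenoxide and carboxylate is reversible under zerovalent palladium, whereas C-allylation gives a stabilised enolate and is final. The chiral ligand pocket selects the face of C8 (R required).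

## Compound list

1 | phloroglucinol | Oc1cc(O)cc(O)c1 | starting material
2 | ethyl 3-oxohexanoate | CCCC(=O)CC(=O)OCC | starting material
3 | 5,7-dihydroxy-4-propyl-2H-chromen-2-one | CCCC1=CC(=O)Oc2cc(O)cc(O)c12 | intermediate
4 | 4-propyl-5,7-bis(trimethylsilyloxy)-2H-chromen-2-one | CCCC1=CC(=O)Oc2cc(O[Si](C)(C)C)cc(O[Si](C)(C)C)c12 | intermediate
5 | diethoxy(methyl){[(4S)-4-propyl-5,7-bis(trimethylsilyloxy)-4H-chromen-2-yl]oxy}silane | CCO[Si](C)(OCC)OC1=C[C@H](CCC)c2c(O[Si](C)(C)C)cc(O[Si](C)(C)C)cc2O1 | intermediate
6 | (4S)-5,7-dihydroxy-4-propylchroman-2-one | Oc1cc(O)cc2OC(=O)C[C@H](CCC)c12 | intermediate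
7 | N-{[(4S)-5,7-dihydroxy-2-oxo-4-propylchroman-8-yl]methylidene}-N-methylmethanaminium chloride | Oc1cc(O)c(C=[N+](C)C)c2OC(=O)C[C@H](CCC)c12.[Cl-] | intermediate
8 | (4S)-5,7-dihydroxy-2-oxo-4-propylchromane-8-carbaldehyde | Oc1cc(O)c(C=O)c2OC(=O)C[C@H](CCC)c12 | intermediate
9 | (4S)-5-(tert-butyldimethylsilyloxy)-7-hydroxy-2-oxo-4-propylchromane-8-carbaldehyde | CC(C)(C)[Si](C)(C)Oc1cc(O)c(C=O)c2OC(=O)C[C@H](CCC)c12 | intermediate
10 | ethyl (S)-lactate | C[C@H](O)C(=O)OCC | starting material
11 | ethyl (S)-2-(tert-butyldimethylsilyloxy)propanoate | C[C@H](O[Si](C)(C)C(C)(C)C)C(=O)OCC | intermediate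
12 | (S)-2-(tert-butyldimethylsilyloxy)propanal | C[C@H](O[Si](C)(C)C(C)(C)C)C=O | intermediate
13 | tert-butyl (S,E)-4-(tert-butyldimethylsilyloxy)pent-2-enoate | C[C@H](O[Si](C)(C)C(C)(C)C)/C=C/C(=O)OC(C)(C)C | intermediate
14 | tert-butyl (S,E)-4-hydroxypent-2-enoate | C[C@H](O)/C=C/C(=O)OC(C)(C)C | intermediate
15 | tert-butyl (R,E)-4-{[(4S)-5-(tert-butyldimethylsilyloxy)-8-formyl-2-oxo-4-propylchroman-7-yl]oxy}pent-2-enoate | CC(C)(C)[Si](C)(C)Oc1cc(O[C@H](C)/C=C/C(=O)OC(C)(C)C)c(C=O)c2OC(=O)C[C@H](CCC)c12 | intermediate
16 | tert-butyl 2-[(4S,8R,9S)-5-(tert-butyldimethylsilyloxy)-8-methyl-2,10-dioxo-4-propyl-3,4,9,10-tetrahydro-2H,8H-pyrano[2,3-f]chromen-9-yl]acetate (8,9-cis) | CC(C)(C)[Si](C)(C)Oc1cc2O[C@H](C)[C@H](CC(=O)OC(C)(C)C)C(=O)c2c3OC(=O)C[C@H](CCC)c13 | intermediate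
17 | 2-[(4S,8R,9S)-5-(tert-butyldimethylsilyloxy)-8-methyl-2,10-dioxo-4-propyl-3,4,9,10-tetrahydro-2H,8H-pyrano[2,3-f]chromen-9-yl]acetic acid | CC(C)(C)[Si](C)(C)Oc1cc2O[C@H](C)[C@H](CC(=O)O)C(=O)c2c3OC(=O)C[C@H](CCC)c13 | intermediate
18 | 2-thioxopyridin-1(2H)-yl ester of 17 | CC(C)(C)[Si](C)(C)Oc1cc2O[C@H](C)[C@H](CC(=O)ON4C=CC=CC4=S)C(=O)c2c3OC(=O)C[C@H](CCC)c13 | intermediate
19 | (4S,8R,9S)-5-(tert-butyldimethylsilyloxy)-8,9-dimethyl-4-propyl-3,4,8,9-tetrahydro-2H,10H-pyrano[2,3-f]chromene-2,10-dione | CC(C)(C)[Si](C)(C)Oc1cc2O[C@H](C)[C@H](C)C(=O)c2c3OC(=O)C[C@H](CCC)c13 | intermediate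
20 | (4S,8R,9S)-5-(tert-butyldimethylsilyloxy)-6-iodo-8,9-dimethyl-4-propyl-3,4,8,9-tetrahydro-2H,10H-pyrano[2,3-f]chromene-2,10-dione | CC(C)(C)[Si](C)(C)Oc1c(I)c2O[C@H](C)[C@H](C)C(=O)c2c3OC(=O)C[C@H](CCC)c13 | intermediate
21 | (R)-limonene | CC1=CC[C@@H](CC1)C(C)=C | starting material
22 | (4R)-1-methyl-4-(prop-1-en-2-yl)-7,8,9-trioxabicyclo[4.2.1]nonane (bridgehead epimers) | CC12CC[C@H](CC(OO1)O2)C(C)=C | intermediate
23 | (3R)-6-oxo-3-(prop-1-en-2-yl)heptanal | O=CC[C@@H](CCC(C)=O)C(C)=C | intermediate
24 | (3R)-6-oxo-3-(prop-1-en-2-yl)heptanoic acid | OC(=O)C[C@@H](CCC(C)=O)C(C)=C | intermediate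
25 | (3R)-6-methyl-3-(prop-1-en-2-yl)hept-6-enoic acid | OC(=O)C[C@@H](CCC(C)=C)C(C)=C | intermediate
26 | 2-thioxopyridin-1(2H)-yl (3R)-6-methyl-3-(prop-1-en-2-yl)hept-6-enoate | S=C1C=CC=CN1OC(=O)C[C@@H](CCC(C)=C)C(C)=C | intermediate
27 | (3S)-3-(iodomethyl)-2,6-dimethylhepta-1,6-diene | IC[C@@H](CCC(C)=C)C(C)=C | intermediate
28 | [(2S)-5-methyl-2-(prop-1-en-2-yl)hex-5-en-1-yl]zinc iodide | I[Zn]C[C@@H](CCC(C)=C)C(C)=C | intermediate
29 | (4S,8R,9S)-5-(tert-butyldimethylsilyloxy)-8,9-dimethyl-6-[(2R)-5-methyl-2-(prop-1-en-2-yl)hex-5-en-1-yl]-4-propyl-3,4,8,9-tetrahydro-2H,10H-pyrano[2,3-f]chromene-2,10-dione | CC(C)(C)[Si](C)(C)Oc1c(C[C@@H](CCC(C)=C)C(C)=C)c2O[C@H](C)[C@H](C)C(=O)c2c3OC(=O)C[C@H](CCC)c13 | intermediate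
30 | (3S)-3-{(2R,3S)-5,7-dihydroxy-2,3-dimethyl-8-[(2R)-5-methyl-2-(prop-1-en-2-yl)hex-5-en-1-yl]-4-oxochroman-6-yl}hexanoic acid | OC(=O)C[C@H](CCC)c1c(O)c(C[C@@H](CCC(C)=C)C(C)=C)c2O[C@H](C)[C@H](C)C(=O)c2c1O | intermediate
31 | 3-methylbut-2-en-1-yl acetate (prenyl acetate) | CC(=O)OCC=C(C)C | starting material
32 | (3S)-3-{(2R,3S,8R)-5-hydroxy-2,3-dimethyl-8-(3-methylbut-2-en-1-yl)-8-[(2R)-5-methyl-2-(prop-1-en-2-yl)hex-5-en-1-yl]-4,7-dioxo-3,4,7,8-tetrahydro-2H-chromen-6-yl}hexanoic acid | C=C(C)CC[C@H](C[C@@]1(CC=C(C)C)C(=O)C([C@@H](CCC)CC(=O)O)=C(O)C2=C1O[C@H](C)[C@H](C)C2=O)C(=C)C | target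

## Step count and risks

Total: 19 steps. Longest linear sequence: 12 steps (steps 1, 2, 3, 4, 8, 9, 10, 11, 12, 17, 18, 19, from phloroglucinol).

Least certain steps:

**Step 9 (key step).** Carbene addition to an aldehyde flanked by two oxygens on an electron-rich ring is slow. During a long reaction, base-mediated enolisation can epimerise C3 toward the trans isomer, and a mismatch between catalyst and the lactate-derived centre would lower facial selectivity.

Fallback, from 15 back to 16: close the ring without stereochemical demand, using 3-benzyl-5-(2-hydroxyethyl)-4-methylthiazolium chloride and Et3N in warm dioxane. This is expected to give mainly the trans isomer, tert-butyl 2-[(4S,8R,9R)-5-(tert-butyldimethylsilyloxy)-8-methyl-2,10-dioxo-4-propyl-3,4,9,10-tetrahydro-2H,8H-pyrano[2,3-f]chromen-9-yl]acetate F1. Deprotonation with LiN(SiMe3)2 in THF at −78 °C gives the lithium enolate F2, in which the C8 methyl sits pseudo-axial to avoid the C9 substituent. Kinetic protonation with 2,6-di-tert-butyl-4-methylphenol from the face opposite that methyl group places the acetate arm cis and returns to 16. C3 is then set by protonation and not by the bond-forming step.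

**Step 19.** Facial discrimination at C8 may be poor, because its two alkyl groups both begin with CH2 and the nearest stereocentre is remote. Competing attack at C6 is also possible.

Fallback, from 30 back to 32: chiral ion-pair alkylation with prenyl bromide (2.2 equiv), N-(9-anthracenylmethyl)cinchoninium or -cinchonidinium bromide (10 mol %, the pseudoenantiomer that gives the 8R product) and CsOH·H2O in toluene at −40 °C. This alkylates the carboxylate as well and gives the prenyl ester of 32, F3. Pd(PPh3)4 and morpholine in THF then remove the ester group and return 32.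

**Step 3.** Competing substitution at the carbon between the two hydroxyl groups, and double formylation, would erode regiochemical purity.

Fallback, from 6 back to 8: steric blocking. Bis-silylation (t-BuMe2SiCl, imidazole, DMF) gives (4S)-5,7-bis(tert-butyldimethylsilyloxy)-4-propylchroman-2-one F4, in which C6 lies between two bulky silyl ethers. Rieche formylation (Cl2CHOMe, AgOSO2CF3, CH2Cl2, −78 °C) should then occur at C8 to give (4S)-5,7-bis(tert-butyldimethylsilyloxy)-2-oxo-4-propylchromane-8-carbaldehyde F5. Bu4NF and AcOH return 8.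

**Step 2.** Hydride transfer to a fully substituted β-carbon crowded by the peri silyloxy group may be slow and poorly face-selective, and any lactone released early can be over-reduced.

Fallback, from 1 back to 6: make the stereocentre by adding the propyl group instead of hydride.
- 1 with ethyl propiolate and ZnCl2 in dioxane at 100 °C gives 5,7-dihydroxy-2H-chromen-2-one F6.
- BnBr and K2CO3 in acetone give 5,7-bis(benzyloxy)-2H-chromen-2-one F7.
- Copper-catalysed conjugate addition of n-PrMgBr (CuBr·SMe2, a Josiphos-type ferrocenyl bisphosphine, t-BuOMe, −78 °C) to the unsubstituted β-carbon gives (4S)-5,7-bis(benzyloxy)-4-propylchroman-2-one F8.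
- H2 over Pd/C returns 6; no alkene is present at this stage.

**Step 17.** Oxidative addition and transmetalation at an iodide between two ortho oxygen substituents may be slow, so protodeiodination and decay of the zinc reagent can take over.

Fallback, from 19 and 27 back to 30: couple on the less hindered free phenol with a boron reagent.
- 19 with Bu4NF and AcOH gives (4S,8R,9S)-5-hydroxy-8,9-dimethyl-4-propyl-3,4,8,9-tetrahydro-2H,10H-pyrano[2,3-f]chromene-2,10-dione F9.
- NIS in MeCN gives its 6-iodo derivative F10.
- 27 is converted with t-BuLi (Et2O, −78 °C) and 9-methoxy-9-borabicyclo[3.3.1]nonane into lithium B-methoxy-B-[(2S)-5-methyl-2-(prop-1-en-2-yl)hex-5-en-1-yl]-9-borabicyclo[3.3.1]nonan-9-uide F11.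
- B-alkyl Suzuki coupling of F11 with F10 (Pd(dppf)Cl2, K3PO4, DMF/H2O, rt) gives (4S,8R,9S)-5-hydroxy-8,9-dimethyl-6-[(2R)-5-methyl-2-(prop-1-en-2-yl)hex-5-en-1-yl]-4-propyl-3,4,8,9-tetrahydro-2H,10H-pyrano[2,3-f]chromene-2,10-dione F12.
- LiOH in THF/H2O opens the lactone and returns 30.

## Further compounds

F1 | step 9 | tert-butyl 2-[(4S,8R,9R)-5-(tert-butyldimethylsilyloxy)-8-methyl-2,10-dioxo-4-propyl-3,4,9,10-tetrahydro-2H,8H-pyrano[2,3-f]chromen-9-yl]acetate (8,9-trans) | CC(C)(C)[Si](C)(C)Oc1cc2O[C@H](C)[C@@H](CC(=O)OC(C)(C)C)C(=O)c2c3OC(=O)C[C@H](CCC)c13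
F2 | step 9 | lithium enolate (C9=C10–O) of F1 | CC(C)(C)[Si](C)(C)Oc1cc2O[C@H](C)C(CC(=O)OC(C)(C)C)=C([O-])c2c3OC(=O)C[C@H](CCC)c13.[Li+]
F3 | step 19 | 3-methylbut-2-en-1-yl ester of 32 | C=C(C)CC[C@H](C[C@@]1(CC=C(C)C)C(=O)C([C@@H](CCC)CC(=O)OCC=C(C)C)=C(O)C2=C1O[C@H](C)[C@H](C)C2=O)C(=C)C
F4 | step 3 | (4S)-5,7-bis(tert-butyldimethylsilyloxy)-4-propylchroman-2-one | CC(C)(C)[Si](C)(C)Oc1cc(O[Si](C)(C)C(C)(C)C)cc2OC(=O)C[C@H](CCC)c12
F5 | step 3 | (4S)-5,7-bis(tert-butyldimethylsilyloxy)-2-oxo-4-propylchromane-8-carbaldehyde | CC(C)(C)[Si](C)(C)Oc1cc(O[Si](C)(C)C(C)(C)C)c(C=O)c2OC(=O)C[C@H](CCC)c12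
F6 | step 2 | 5,7-dihydroxy-2H-chromen-2-one | O=C1C=Cc2c(O)cc(O)cc2O1
F7 | step 2 | 5,7-bis(benzyloxy)-2H-chromen-2-one | O=C1C=Cc2c(OCc3ccccc3)cc(OCc3ccccc3)cc2O1
F8 | step 2 | (4S)-5,7-bis(benzyloxy)-4-propylchroman-2-one | O=C1C[C@H](CCC)c2c(OCc3ccccc3)cc(OCc3ccccc3)cc2O1
F9 | step 17 | (4S,8R,9S)-5-hydroxy-8,9-dimethyl-4-propyl-3,4,8,9-tetrahydro-2H,10H-pyrano[2,3-f]chromene-2,10-dione | Oc1cc2O[C@H](C)[C@H](C)C(=O)c2c3OC(=O)C[C@H](CCC)c13
F10 | step 17 | (4S,8R,9S)-5-hydroxy-6-iodo-8,9-dimethyl-4-propyl-3,4,8,9-tetrahydro-2H,10H-pyrano[2,3-f]chromene-2,10-dione | Oc1c(I)c2O[C@H](C)[C@H](C)C(=O)c2c3OC(=O)C[C@H](CCC)c13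
F11 | step 17 | lithium B-methoxy-B-[(2S)-5-methyl-2-(prop-1-en-2-yl)hex-5-en-1-yl]-9-borabicyclo[3.3.1]nonan-9-uide | [Li+].CO[B-]1(C[C@@H](CCC(C)=C)C(C)=C)C2CCCC1CCC2
F12 | step 17 | (4S,8R,9S)-5-hydroxy-8,9-dimethyl-6-[(2R)-5-methyl-2-(prop-1-en-2-yl)hex-5-en-1-yl]-4-propyl-3,4,8,9-tetrahydro-2H,10H-pyrano[2,3-f]chromene-2,10-dione | Oc1c(C[C@@H](CCC(C)=C)C(C)=C)c2O[C@H](C)[C@H](C)C(=O)c2c3OC(=O)C[C@H](CCC)c13
A1 | alternative 1 | dioxinone precursor: quaternary carbon bearing prenyl, arm, the cis-2,3-dimethyl-4-oxo-2,3-dihydropyran-6-yl group and a 2,2-dimethyl-4-oxo-1,3-dioxin-6-yl group whose C5 carries the allyl hexanoate chain | C=C(C)CC[C@H](C[C@@](C1=CC(=O)[C@@H](C)[C@@H](C)O1)(CC=C(C)C)C1=C([C@@H](CCC)CC(=O)OCC=C)C(=O)OC(C)(C)O1)C(=C)C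
A2 | alternative 1 | allyl ester of 32 | C=C(C)CC[C@H](C[C@@]1(CC=C(C)C)C(=O)C([C@@H](CCC)CC(=O)OCC=C)=C(O)C2=C1O[C@H](C)[C@H](C)C2=O)C(=C)C
A3 | alternative 2 | acyclic methyl ester on the quaternary carbon with an (E)-β-methoxy enone chain ending in the tert-butyl hexanoate unit | C=C(C)CC[C@H](C[C@@](C(=O)/C=C(/OC)C[C@@H](CCC)CC(=O)OC(C)(C)C)(CC=C(C)C)C(=O)OC)C(=C)C
A4 | alternative 2 | 5-O-methyl ring A with the tert-butyl-protected acid chain | C=C(C)CC[C@H](C[C@@]1(CC=C(C)C)C(O)=C([C@@H](CCC)CC(=O)OC(C)(C)C)C(OC)=CC1=O)C(=C)C
A5 | alternative 3 | prochiral 6,6-dialkyl-3-hydroxy-5-methoxycyclohexa-2,4-dienone (ring carbon C8 undefined; the two ring halves exchange by tautomerism) | C=C(C)CC[C@H](CC1(CC=C(C)C)C(O)=CC(OC)=CC1=O)C(=C)C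
A6 | alternative 3 | (E)-hex-2-enoic anhydride | CCC/C=C/C(=O)OC(=O)/C=C/CCC
A7 | alternative 3 | O7 enol lactone with C8 and the propyl-bearing carbon set | C=C(C)CC[C@H](C[C@@]1(CC=C(C)C)C2=C(C(OC)=CC1=O)[C@@H](CCC)CC(=O)O2)C(=C)C
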